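The data are simulated with made-up constants; the scatter is artificial.

The south-east run could not keep its opening pace: at 0.0902 min⁻¹ of the charge, read at 1.33 min, target would have taken the whole charge within 11.1 min, yet it stood at 42 % at 8.00 min.

| flask | starting material | remark | time |
|---|---|---|---|
| south-east | 0.96 M | run made earlier |  |
| flask | 0.64 M |  | 80 min |
south-east run (percent of the starting material charged)

| time / min | isomer of the product / % | target / % |
|---|---|---|
| 0.667 | 0 | 5 |
| 1.33 | 1 | 12 |
| 3.00 | 1 | 24 |
| 8.00 | 4 | 42 |

(scatter of a reading: 1.5 percentage points)
* share of isomer of the product in isomer of the product plus target at 8.0 s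
* share of isomer of the product in isomer of the product plus target at 3.0 min
* share of isomer of the product in isomer of the product plus target at 80 min
* which of isomer of the product and target there is more of at 80 min
- on the list of suspects stand: starting material <-> isomer of the product; starting material <-> target; starting material <-> third isomer

I took each step as first order, so the south-east percentages carry over to the flask at 0.64 M. Target's pace between 3.00 min and 8.00 min was 0.0360 min⁻¹, slower than at the start. If nothing had yet returned, about 39.9 % of the starting material stood at 5.50 min, which means a decay of 0.167 min⁻¹ and a half-life near 4.15 min.

On the first rung, 8.0 s and 3.0 min are both shorter than that half-life, so I put the share at both times at the pooled reading, 6.74 %. On the next rung, by 8.00 min in the south-east run, I reckoned about 26.3 % of the starting material remaining, which left 27.7 % unread, perhaps third isomer.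

The slowest rung is the isomer's clock, the fraction of the starting material present that becomes isomer of the product each minute, 0.00608 min⁻¹. Its time, 164 min, exceeds 80 min, so I expected kinetic control. Going round once more, I put 26.3 % back in as a round figure for the starting material up to 80 min: my estimate for isomer of the product came to about 15.5 %, against target near 54.0 %, a share near 22.3 %.

The forecast, higher than my estimate at 80 min, gave 7 %, 7.5 % and 28 %, with target ahead: “target probably still leads”.

The flask gives 4.47 %, 4.65 % and 11.7 %, with target ahead.

    starting material ⇌ isomer of the product (K = 24.2, k = 8.92 × 10⁻⁵ s⁻¹)
    starting material ⇌ target (K = 4.40, k = 0.00191 s⁻¹)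
    starting material ⇌ third isomer (K = 1.09, k = 0.00167 s⁻¹)

At 80.0 min the flask held 13.9 % starting material and 15.5 % third isomer. From 40.0 min onward, the clock on its starting material gives 3.54 % more isomer of the product, and the flask gained 3 percentage points. In the neighbour flask at 0.38 M, the clock on 13.9 % starting material gives 8.46 × 10⁻⁴ min⁻¹ of its charge, and its share at 80.0 min stands at 11.7 %.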